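The target is cut at the tetrahydrofuran C2–C3 bond. Because the ring B aryl at C2, the CH2OH carbon on C3 and the ring A benzyl carbon on C4 are all cis, the two side-chain carbons on C3 and C4 are tied together as a γ-lactone whose ring oxygen sits on the ring A benzylic carbon. A rhodium carbene at the lactone α-carbon then inserts into the ring B benzylic ether C–H bond, closing the tetrahydrofuran and setting C2 and C3 in one operation. The precursor is a trans-5-aryl-4-[(arylmethoxy)methyl]-3-diazo-γ-butyrolactone carrying the silylated bis(dihydrobenzofuran) unit; the lactone is later opened reductively at the ring A benzylic C–O bond.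

Key step: step 27

Remark: the ring A benzylic stereocentre made in step 22 is erased in step 29; it serves only to give the trans lactone that the key step needs. Both enantiomers of 4-benzyl-1,3-oxazolidin-2-one are taken as commercial.

Abbreviations: TBS = tert-butyldimethylsilyl; TIPS = triisopropylsilyl; ArA = 3-methoxy-4-(TIPS-oxy)phenyl (ring A). Ring B and ring C are the benzo rings of dihydrobenzofuran 1 and dihydrobenzofuran 2; ring D is the terminal guaiacyl ring. CD = (2S,3R)-3-[(TBS-oxy)methyl]-2-[4-(TBS-oxy)-3-methoxyphenyl]-7-methoxy-2,3-dihydro-1-benzofuran-5-yl. BCD = (2R,3S)-3-[(TBS-oxy)methyl]-2-(CD)-7-methoxy-2,3-dihydro-1-benzofuran-5-yl. "Desilylated BCD" is BCD with its three silyl groups replaced by H.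

Step 1
Reactants: 1 vanillin
Product: 2 3-methoxy-4-[(triisopropylsilyl)oxy]benzaldehyde
Conditions: TIPSCl, imidazole, DMF, rt
Reagents that add atoms: triisopropylsilyl chloride, CC(C)[Si](Cl)(C(C)C)C(C)C
Why: Silylation of the phenol with a silyl chloride and imidazole; the bulky TIPS ether is chosen so that the aryl silyl ether survives the enolborination, hydride and LiOOH steps that follow.

Step 2
Reactants: 3 methyl vanillate
Product: 4 methyl 3-methoxy-4-(prop-2-en-1-yloxy)benzoate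
Conditions: allyl bromide, K2CO3, acetone, reflux
Reagents that add atoms: allyl bromide, C=CCBr
Why: Williamson ether synthesis on the phenoxide with a reactive allylic bromide.

Step 3
Reactants: 4 methyl 3-methoxy-4-(prop-2-en-1-yloxy)benzoate
Product: 5 methyl 4-hydroxy-3-methoxy-5-(prop-2-en-1-yl)benzoate
Conditions: PhNEt2, 200 °C, sealed tube
Reagents that add atoms: none
Why: Aromatic Claisen rearrangement; the [3,3] shift can only reach the free ortho carbon C5, and rearomatisation gives the 5-allyl phenol.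

Step 4
Reactants: 5 methyl 4-hydroxy-3-methoxy-5-(prop-2-en-1-yl)benzoate
Product: 6 methyl 4-(TBS-oxy)-3-methoxy-5-(prop-2-en-1-yl)benzoate
Conditions: TBSCl, imidazole, DMF, 40 °C
Reagents that add atoms: tert-butyldimethylsilyl chloride, CC(C)(C)[Si](C)(C)Cl
Why: Silylation of the hindered phenol (flanked by OMe and allyl) under imidazole catalysis, masking the oxygen that later becomes the dihydrobenzofuran oxygen of ring B or ring C.

Step 5
Reactants: 6 methyl 4-(TBS-oxy)-3-methoxy-5-(prop-2-en-1-yl)benzoate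
Product: 8 [2-(TBS-oxy)-3-methoxy-5-(methoxycarbonyl)phenyl]acetic acid, via arylacetaldehyde 7 (not isolated)
Conditions: O3, CH2Cl2, −78 °C; Me2S, −78 °C → rt; then NaClO2, NaH2PO4, 2-methyl-2-butene, t-BuOH/H2O, rt
Reagents that add atoms: ozone, [O-][O+]=O; sodium chlorite, [Na+].[O-]Cl=O
Why: Ozonolysis of the terminal alkene, which reacts far faster than the ester-deactivated arene, followed by Pinnick oxidation of the crude arylacetaldehyde.

Step 6
Reactants: 8 [2-(TBS-oxy)-3-methoxy-5-(methoxycarbonyl)phenyl]acetic acid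
Product: 9 [2-(TBS-oxy)-3-methoxy-5-(methoxycarbonyl)phenyl]acetyl chloride
Conditions: (COCl)2, DMF (cat.), CH2Cl2, 0 °C → rt; evaporate (toluene chase), use crude at once
Reagents that add atoms: oxalyl chloride, ClC(=O)C(=O)Cl
Why: Acid chloride formation through the Vilsmeier-type chloroiminium salt from oxalyl chloride and DMF; all by-products are volatile, so one batch of the crude acid chloride, obtained by evaporation, can be divided between the two auxiliary acylations, and the hindered aryl TBS ether and the methyl ester should tolerate the brief exposure to HCl.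

Step 7
Reactants: 9 [2-(TBS-oxy)-3-methoxy-5-(methoxycarbonyl)phenyl]acetyl chloride; 10 (S)-4-benzyl-1,3-oxazolidin-2-one
Product: 11 methyl 3-{2-[(4S)-4-benzyl-2-oxo-1,3-oxazolidin-3-yl]-2-oxoethyl}-4-(TBS-oxy)-5-methoxybenzoate
Conditions: 10, Et3N, LiCl, THF, −20 °C; then 9 (slow addition), −20 °C → rt
Reagents that add atoms: none
Why: N-acylation of the oxazolidinone by an acid chloride under Et3N/LiCl activation (the lithium-coordinated carbamate is acylated at nitrogen), conditions mild enough for the methyl ester and the aryl silyl ether.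

Step 8
Reactants: 11 (S)-auxiliary arylacetyl imide; 2 3-methoxy-4-(TIPS-oxy)benzaldehyde
Product: 13 Evans-syn aldol adduct, methyl 3-[(1S,2S)-1-{[(4S)-4-benzyl-2-oxo-1,3-oxazolidin-3-yl]carbonyl}-2-hydroxy-2-(ArA)ethyl]-4-(TBS-oxy)-5-methoxybenzoate, via dibutylboron enolate 12 (not isolated)
Conditions: Bu2BOTf, i-Pr2NEt, CH2Cl2, −78 → 0 °C; then 2, −78 → 0 °C; pH 7 buffer, MeOH, H2O2, 0 °C
Reagents that add atoms: none
Why: Evans boron aldol reaction; the Z-boron enolate reacts through a Zimmerman–Traxler chair with the benzyl group of the auxiliary blocking one face, which sets the α-carbon (future C3 of dihydrobenzofuran 2) as S and gives the syn adduct.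

Step 9
Reactants: 13 Evans-syn aldol adduct
Product: 14 methyl 3-[(1S,2R)-1,3-dihydroxy-1-(ArA)propan-2-yl]-4-(TBS-oxy)-5-methoxybenzoate
Conditions: LiBH4, MeOH (1 equiv), THF, 0 °C
Reagents that add atoms: none
Why: Reductive cleavage of the N-acyloxazolidinone with LiBH4 to the primary alcohol, fast at 0 °C while the electron-rich methyl benzoate is reduced only slowly; no stereocentre is touched.

Step 10
Reactants: 14 silylated 1,3-diol
Product: 16 methyl (2S,3R)-2-(4-hydroxy-3-methoxyphenyl)-3-(hydroxymethyl)-7-methoxy-2,3-dihydro-1-benzofuran-5-carboxylate (2,3-trans), via desilylated triol 15 (not isolated)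
Conditions: TBAF, THF, 0 °C; then TsOH·H2O (slight excess over TBAF), rt
Reagents that add atoms: none
Why: Fluoride desilylation, then acid-catalysed intramolecular etherification of the p-hydroxybenzylic alcohol through its quinone methide or benzylic cation (phenylcoumaran formation, 5-exo-trig); C2 should be set trans to the C3 hydroxymethyl group because attack occurs anti to that group and the closure is reversible under acid, while C3, fixed in step 8, is not touched.

Step 11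
Reactants: 16 dihydrobenzofuran 2 phenol alcohol
Product: 17 methyl (2S,3R)-3-[(TBS-oxy)methyl]-2-[4-(TBS-oxy)-3-methoxyphenyl]-7-methoxy-2,3-dihydro-1-benzofuran-5-carboxylate (CD–CO2Me)
Conditions: TBSCl (excess), imidazole, DMF, rt
Reagents that add atoms: tert-butyldimethylsilyl chloride, CC(C)(C)[Si](C)(C)Cl
Why: Silylation of the ring D phenol and the primary alcohol with a silyl chloride and imidazole.

Step 12
Reactants: 17 CD–CO2Me
Product: 18 CD–CH2OH
Conditions: i-Bu2AlH, CH2Cl2, −78 → 0 °C; aq. potassium sodium tartrate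
Reagents that add atoms: none
Why: Hydride reduction of the methyl ester to the benzylic alcohol with i-Bu2AlH, to which silyl ethers and the dihydrobenzofuran are inert.

Step 13
Reactants: 18 CD–CH2OH
Product: 19 CD–CHO
Conditions: MnO2, CH2Cl2, rt
Reagents that add atoms: none
Why: Chemoselective oxidation of the benzylic alcohol to the aldehyde with MnO2, which leaves silyl ethers and the dihydrobenzofuran benzylic ether alone.

Step 14
Reactants: 9 [2-(TBS-oxy)-3-methoxy-5-(methoxycarbonyl)phenyl]acetyl chloride; 20 (R)-4-benzyl-1,3-oxazolidin-2-one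
Product: 21 methyl 3-{2-[(4R)-4-benzyl-2-oxo-1,3-oxazolidin-3-yl]-2-oxoethyl}-4-(TBS-oxy)-5-methoxybenzoate
Conditions: 20, Et3N, LiCl, THF, −20 °C; then 9 (slow addition), −20 °C → rt
Reagents that add atoms: none
Why: Same acid chloride N-acylation as step 7, run on a second portion of the batch of 9, now with the enantiomeric auxiliary because dihydrobenzofuran 1 has the opposite absolute configuration to dihydrobenzofuran 2.

Step 15
Reactants: 21 (R)-auxiliary arylacetyl imide; 19 CD–CHO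
Product: 23 Evans-syn aldol adduct, methyl 3-[(1R,2R)-1-{[(4R)-4-benzyl-2-oxo-1,3-oxazolidin-3-yl]carbonyl}-2-hydroxy-2-(CD)ethyl]-4-(TBS-oxy)-5-methoxybenzoate, via dibutylboron enolate 22 (not isolated)
Conditions: Bu2BOTf, i-Pr2NEt, CH2Cl2, −78 → 0 °C; then 19, −78 → 0 °C; pH 7 buffer, MeOH, H2O2, 0 °C
Reagents that add atoms: none
Why: Evans boron aldol reaction under reagent control of the (R)-auxiliary (Z-enolate, Zimmerman–Traxler chair), which sets the α-carbon (future C3 of dihydrobenzofuran 1) as R in the adduct regardless of the remote stereocentres of 19.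

Step 16
Reactants: 23 Evans-syn aldol adduct
Product: 24 methyl 3-[(1R,2S)-1,3-dihydroxy-1-(CD)propan-2-yl]-4-(TBS-oxy)-5-methoxybenzoate
Conditions: LiBH4, MeOH (1 equiv), THF, 0 °C
Reagents that add atoms: none
Why: Reductive removal of the auxiliary with LiBH4 as in step 9, without change at any stereocentre.

Step 17
Reactants: 24 silylated 1,3-diol
Product: 26 methyl (2R,3S)-3-(hydroxymethyl)-2-[(2S,3R)-2-(4-hydroxy-3-methoxyphenyl)-3-(hydroxymethyl)-7-methoxy-2,3-dihydro-1-benzofuran-5-yl]-7-methoxy-2,3-dihydro-1-benzofuran-5-carboxylate, via desilylated pentaol 25 (not isolated)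
Conditions: TBAF, THF, 0 °C; then TsOH·H2O (slight excess over TBAF), 0 °C → rt
Reagents that add atoms: none
Why: Fluoride desilylation then acid-catalysed phenylcoumaran closure as in step 10, ionisation occurring at the ring C benzylic alcohol (para to the ether oxygen of dihydrobenzofuran 2) and the ring B phenol closing trans to the hydroxymethyl group; any reversible opening of dihydrobenzofuran 2 recloses to the same trans isomer because its C3 centre is fixed.

Step 18
Reactants: 26 bis(dihydrobenzofuran) triol ester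
Product: 27 BCD–CO2Me
Conditions: TBSCl (excess), imidazole, DMF, rt
Reagents that add atoms: tert-butyldimethylsilyl chloride, CC(C)(C)[Si](C)(C)Cl
Why: Silylation of the ring D phenol and both primary alcohols with a silyl chloride and imidazole.

Step 19
Reactants: 27 BCD–CO2Me
Product: 28 BCD–CH2OH
Conditions: i-Bu2AlH, CH2Cl2, −78 → 0 °C; aq. potassium sodium tartrate
Reagents that add atoms: none
Why: Hydride reduction of the ester to the ring B benzylic alcohol with i-Bu2AlH, as in step 12.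

Step 20
Reactants: 28 BCD–CH2OH
Product: 29 BCD–CH2 2,2,2-trichloroacetimidate
Conditions: Cl3CCN, DBU (cat.), CH2Cl2, 0 °C
Reagents that add atoms: trichloroacetonitrile, ClC(Cl)(Cl)C#N
Why: Base-catalysed addition of the alcohol to trichloroacetonitrile (trichloroacetimidate formation); the imidate is used at once because 4-alkoxybenzyl imidates rearrange on standing.

Step 21
Reactants: 30 4-methoxy-4-oxobutanoic acid; 10 (S)-4-benzyl-1,3-oxazolidin-2-one
Product: 32 methyl 4-[(4S)-4-benzyl-2-oxo-1,3-oxazolidin-3-yl]-4-oxobutanoate, via mixed pivalic anhydride 31 (not isolated)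
Conditions: PivCl, Et3N, THF, −20 °C; then 10, LiCl, rt
Reagents that add atoms: none
Why: N-acylation of the oxazolidinone through the mixed pivalic anhydride under Et3N/LiCl activation, attack occurring at the unhindered succinyl and not the pivaloyl carbonyl.

Step 22
Reactants: 32 succinate imide; 2 3-methoxy-4-(TIPS-oxy)benzaldehyde
Product: 35 (4S)-4-benzyl-3-{[(2S,3S)-2-(ArA)-5-oxooxolan-3-yl]carbonyl}-1,3-oxazolidin-2-one (trans lactone), via dibutylboron enolate 33 (not isolated), via syn aldol adduct 34 (not isolated)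
Conditions: Bu2BOTf, i-Pr2NEt, CH2Cl2, −78 → 0 °C; then 2, −78 → 0 °C; pH 7 buffer, MeOH, H2O2, 0 °C; then PPTS (cat.), CH2Cl2, rt
Reagents that add atoms: none
Why: Evans boron aldol reaction of the succinate imide (Z-enolate, Zimmerman–Traxler chair, auxiliary-controlled face) to the syn adduct (3S,4S), whose hydroxyl then closes on the methyl ester (5-exo-trig lactonisation) and so converts the syn relation into the trans-4,5-disubstituted γ-lactone.

Step 23
Reactants: 35 trans lactone imide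
Product: 37 (2S,3S)-2-(ArA)-5-oxooxolane-3-carboxylic acid, via peroxy acid 36 (not isolated)
Conditions: LiOH, H2O2, THF/H2O, 0 °C; Na2SO3; HCl to pH 2
Reagents that add atoms: hydrogen peroxide, OO
Why: Exocyclic cleavage of the imide by LiOOH and sulfite reduction of the peroxy acid; at 0 °C the hindered aryl TIPS ether should persist and acidification keeps the γ-lactone closed.

Step 24
Reactants: 37 lactone acid
Product: 38 (4R,5S)-4-(hydroxymethyl)-5-(ArA)oxolan-2-one
Conditions: BH3·SMe2, THF, 0 °C → rt; MeOH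
Reagents that add atoms: none
Why: Chemoselective borane reduction of the carboxylic acid in the presence of the lactone, under non-basic conditions that avoid acyl migration of the lactone to the new primary alcohol.

Step 25
Reactants: 38 hydroxymethyl lactone; 29 BCD–CH2 trichloroacetimidate
Product: 39 (4R,5S)-4-{[(BCD)methoxy]methyl}-5-(ArA)oxolan-2-one
Conditions: La(OTf)3 (5 mol%), toluene, rt
Reagents that add atoms: none
Why: Acid-catalysed O-alkylation with a benzylic trichloroacetimidate (the 4-alkoxybenzyl imidate ionises under a mild Lewis acid), chosen because basic Williamson conditions would let the hydroxymethyl lactone translactonise.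

Step 26
Reactants: 39 ether lactone
Product: 42 (4R,5S)-3-diazo-4-{[(BCD)methoxy]methyl}-5-(ArA)oxolan-2-one, via lithium enolate 40 (not isolated), via trifluoroacetyl lactone 41 (not isolated)
Conditions: LiN(SiMe3)2, THF, −78 °C; CF3CO2CH2CF3, −78 °C; aq. NH4Cl; then MsN3, Et3N, H2O (1 equiv), MeCN, rt
Reagents that add atoms: methanesulfonyl azide, CS(=O)(=O)N=[N+]=[N-]
Why: Detrifluoroacetylative Regitz diazo transfer: the lactone enolate is trifluoroacetylated to activate the α-carbon, and the sulfonyl azide with Et3N then transfers N2 with loss of the trifluoroacetyl group; C4 and C5 are not epimerisable under these conditions.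

Step 27
Reactants: 42 diazo lactone
Product: 43 (1S,2R,5R,6S)-2-(BCD)-6-(ArA)-3,7-dioxabicyclo[3.3.0]octan-8-one (ring B aryl endo, ring A aryl exo)
Conditions: Rh2(OAc)4 (2 mol%), CH2Cl2, reflux, slow addition of 42 at high dilution
Reagents that add atoms: none
Why: Dirhodium tetraacetate, a divalent rhodium carboxylate dimer, expels N2 from 42 to give an electrophilic rhodium carbene at the lactone α-carbon, which inserts into one of the two ring B benzylic ether C–H bonds through a concerted, asynchronous three-centre transition state with hydride-transfer character. The closest known reaction type is the Rh2(OAc)4-catalysed 1,5 C–H insertion of trans-4-[(benzyloxy)methyl]-5-aryl-3-diazo-γ-butyrolactones, which gives endo,exo-furofuranones. The tetrahydrofuran closes in the 1,5-insertion mode (five-membered ring from the carbene carbon, C4, CH2, O and the benzylic carbon) and is necessarily cis-fused to the lactone, so C3 of the future tetrahydrofuran is set cis to C4 by the existing C4 stereocentre. At C2 the ring B aryl group should take the endo (concave) position because, in the chair-like insertion transition state on the trans-lactone template, the aryl group lies pseudo-equatorial and away from the dirhodium ligand sphere; the insertion is concerted and irreversible, so this kinetic preference delivers the all-cis C2/C3/C4 triad. The step needs site selectivity over 1,2-hydride migration from C4–H and over remote benzylic and α-silyloxy C–H bonds: only the OCH2 group can reach the carbene through a five-membered transition state, and its C–H bonds are activated by the ether oxygen and by the electron-rich ring B (para oxygen of dihydrobenzofuran 1). All O–H groups are silylated to exclude O–H insertion, and slow addition at high dilution suppresses carbene dimerisation.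

Step 28
Reactants: 43 silylated furofuranone
Product: 44 (1S,2R,5R,6S)-2-(desilylated BCD)-6-(4-hydroxy-3-methoxyphenyl)-3,7-dioxabicyclo[3.3.0]octan-8-one
Conditions: TBAF, AcOH (1:1), THF, 0 °C → rt
Reagents that add atoms: none
Why: Fluoride cleavage of all four silyl ethers, buffered with AcOH so that the ring A phenol stays protonated and the p-hydroxybenzylic lactone is not yet opened.

Step 29
Reactants: 44 desilylated furofuranone
Product: 46 (2R,3S,4R)-2-(desilylated BCD)-4-(4-hydroxy-3-methoxybenzyl)oxolane-3-carboxylic acid, via quinone methide carboxylate 45 (not isolated)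
Conditions: NaBH4, DBU, THF/i-PrOH, 0 °C → rt; aq. citric acid
Reagents that add atoms: none
Why: Base-triggered 1,6-elimination of the ring A p-hydroxybenzylic carboxylate to a p-quinone methide and immediate 1,6-addition of hydride (the reduction known for p-hydroxybenzyl esters); only ring A combines a free para phenol with a good benzylic leaving group, strain release in the bicyclic lactone favours opening, and C2, C3 and C4 are not involved.

Step 30
Reactants: 46 tetrahydrofuran carboxylic acid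
Product: 47 CNP0395728.1, the (2R,3R,4R) all-cis tetrahydrofuran target
Conditions: BH3·THF (excess), THF, 0 °C → rt; MeOH; aq. NH4Cl
Reagents that add atoms: none
Why: Borane reduction of the carboxylic acid to the primary alcohol, which tolerates free phenols, alcohols and benzylic ethers and does not epimerise the all-cis C3 centre.

Compound list

1 | vanillin (4-hydroxy-3-methoxybenzaldehyde) | COc1cc(C=O)ccc1O | starting material
2 | 3-methoxy-4-[(triisopropylsilyl)oxy]benzaldehyde | COc1cc(C=O)ccc1O[Si](C(C)C)(C(C)C)C(C)C | intermediate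
3 | methyl vanillate (methyl 4-hydroxy-3-methoxybenzoate) | COC(=O)c1ccc(O)c(OC)c1 | starting material
4 | methyl 3-methoxy-4-(prop-2-en-1-yloxy)benzoate | COC(=O)c1ccc(OCC=C)c(OC)c1 | intermediate
5 | methyl 4-hydroxy-3-methoxy-5-(prop-2-en-1-yl)benzoate | COC(=O)c1cc(CC=C)c(O)c(OC)c1 | intermediate
6 | methyl 4-(TBS-oxy)-3-methoxy-5-(prop-2-en-1-yl)benzoate | COC(=O)c1cc(CC=C)c(O[Si](C)(C)C(C)(C)C)c(OC)c1 | intermediate
7 | methyl 4-(TBS-oxy)-3-methoxy-5-(2-oxoethyl)benzoate (formed in situ) | COC(=O)c1cc(CC=O)c(O[Si](C)(C)C(C)(C)C)c(OC)c1 | intermediate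
8 | [2-(TBS-oxy)-3-methoxy-5-(methoxycarbonyl)phenyl]acetic acid | COC(=O)c1cc(CC(=O)O)c(O[Si](C)(C)C(C)(C)C)c(OC)c1 | intermediate
9 | [2-(TBS-oxy)-3-methoxy-5-(methoxycarbonyl)phenyl]acetyl chloride | COC(=O)c1cc(CC(=O)Cl)c(O[Si](C)(C)C(C)(C)C)c(OC)c1 | intermediate
10 | (S)-4-benzyl-1,3-oxazolidin-2-one | O=C1N[C@@H](Cc2ccccc2)CO1 | starting material
11 | methyl 3-{2-[(4S)-4-benzyl-2-oxo-1,3-oxazolidin-3-yl]-2-oxoethyl}-4-(TBS-oxy)-5-methoxybenzoate | COC(=O)c1cc(CC(=O)N2[C@@H](Cc3ccccc3)COC2=O)c(O[Si](C)(C)C(C)(C)C)c(OC)c1 | intermediate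
12 | (Z)-dibutylboron enolate of 11 (formed in situ) | COC(=O)c1cc(/C=C(\OB(CCCC)CCCC)N2[C@@H](Cc3ccccc3)COC2=O)c(O[Si](C)(C)C(C)(C)C)c(OC)c1 | intermediate
13 | methyl 3-[(1S,2S)-1-{[(4S)-4-benzyl-2-oxo-1,3-oxazolidin-3-yl]carbonyl}-2-hydroxy-2-(ArA)ethyl]-4-(TBS-oxy)-5-methoxybenzoate | COC(=O)c1cc(OC)c(O[Si](C)(C)C(C)(C)C)c(c1)[C@H](C(=O)N1[C@@H](Cc2ccccc2)COC1=O)[C@H](O)c1ccc(O[Si](C(C)C)(C(C)C)C(C)C)c(OC)c1 | intermediate
14 | methyl 3-[(1S,2R)-1,3-dihydroxy-1-(ArA)propan-2-yl]-4-(TBS-oxy)-5-methoxybenzoate | COC(=O)c1cc(OC)c(O[Si](C)(C)C(C)(C)C)c(c1)[C@H](CO)[C@H](O)c1ccc(O[Si](C(C)C)(C(C)C)C(C)C)c(OC)c1 | intermediate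
15 | methyl 3-[(1S,2R)-1,3-dihydroxy-1-(4-hydroxy-3-methoxyphenyl)propan-2-yl]-4-hydroxy-5-methoxybenzoate (formed in situ) | COC(=O)c1cc(OC)c(O)c(c1)[C@H](CO)[C@H](O)c1ccc(O)c(OC)c1 | intermediate
16 | methyl (2S,3R)-2-(4-hydroxy-3-methoxyphenyl)-3-(hydroxymethyl)-7-methoxy-2,3-dihydro-1-benzofuran-5-carboxylate | COC(=O)c1cc(OC)c2c(c1)[C@H](CO)[C@@H](c1ccc(O)c(OC)c1)O2 | intermediate
17 | methyl (2S,3R)-3-[(TBS-oxy)methyl]-2-[4-(TBS-oxy)-3-methoxyphenyl]-7-methoxy-2,3-dihydro-1-benzofuran-5-carboxylate (CD–CO2Me) | COC(=O)c1cc(OC)c2c(c1)[C@H](CO[Si](C)(C)C(C)(C)C)[C@@H](c1ccc(O[Si](C)(C)C(C)(C)C)c(OC)c1)O2 | intermediate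
18 | CD–CH2OH, the 5-(hydroxymethyl) analogue of 17 | OCc1cc(OC)c2c(c1)[C@H](CO[Si](C)(C)C(C)(C)C)[C@@H](c1ccc(O[Si](C)(C)C(C)(C)C)c(OC)c1)O2 | intermediate
19 | CD–CHO, the 5-carbaldehyde analogue of 17 | O=Cc1cc(OC)c2c(c1)[C@H](CO[Si](C)(C)C(C)(C)C)[C@@H](c1ccc(O[Si](C)(C)C(C)(C)C)c(OC)c1)O2 | intermediate
20 | (R)-4-benzyl-1,3-oxazolidin-2-one | O=C1N[C@H](Cc2ccccc2)CO1 | starting material
21 | methyl 3-{2-[(4R)-4-benzyl-2-oxo-1,3-oxazolidin-3-yl]-2-oxoethyl}-4-(TBS-oxy)-5-methoxybenzoate | COC(=O)c1cc(CC(=O)N2[C@H](Cc3ccccc3)COC2=O)c(O[Si](C)(C)C(C)(C)C)c(OC)c1 | intermediate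
22 | (Z)-dibutylboron enolate of 21 (formed in situ) | COC(=O)c1cc(/C=C(\OB(CCCC)CCCC)N2[C@H](Cc3ccccc3)COC2=O)c(O[Si](C)(C)C(C)(C)C)c(OC)c1 | intermediate
23 | methyl 3-[(1R,2R)-1-{[(4R)-4-benzyl-2-oxo-1,3-oxazolidin-3-yl]carbonyl}-2-hydroxy-2-(CD)ethyl]-4-(TBS-oxy)-5-methoxybenzoate | COC(=O)c1cc(OC)c(O[Si](C)(C)C(C)(C)C)c(c1)[C@@H](C(=O)N1[C@H](Cc2ccccc2)COC1=O)[C@@H](O)c1cc(OC)c2c(c1)[C@H](CO[Si](C)(C)C(C)(C)C)[C@@H](c1ccc(O[Si](C)(C)C(C)(C)C)c(OC)c1)O2 | intermediate
24 | methyl 3-[(1R,2S)-1,3-dihydroxy-1-(CD)propan-2-yl]-4-(TBS-oxy)-5-methoxybenzoate | COC(=O)c1cc(OC)c(O[Si](C)(C)C(C)(C)C)c(c1)[C@@H](CO)[C@@H](O)c1cc(OC)c2c(c1)[C@H](CO[Si](C)(C)C(C)(C)C)[C@@H](c1ccc(O[Si](C)(C)C(C)(C)C)c(OC)c1)O2 | intermediate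
25 | fully desilylated analogue of 24 (formed in situ) | COC(=O)c1cc(OC)c(O)c(c1)[C@@H](CO)[C@@H](O)c1cc(OC)c2c(c1)[C@H](CO)[C@@H](c1ccc(O)c(OC)c1)O2 | intermediate
26 | methyl (2R,3S)-3-(hydroxymethyl)-2-[(2S,3R)-2-(4-hydroxy-3-methoxyphenyl)-3-(hydroxymethyl)-7-methoxy-2,3-dihydro-1-benzofuran-5-yl]-7-methoxy-2,3-dihydro-1-benzofuran-5-carboxylate | COC(=O)c1cc(OC)c2c(c1)[C@@H](CO)[C@H](c1cc(OC)c3c(c1)[C@H](CO)[C@@H](c1ccc(O)c(OC)c1)O3)O2 | intermediate
27 | BCD–CO2Me, the tris-TBS ether of 26 | COC(=O)c1cc(OC)c2c(c1)[C@@H](CO[Si](C)(C)C(C)(C)C)[C@H](c1cc(OC)c3c(c1)[C@H](CO[Si](C)(C)C(C)(C)C)[C@@H](c1ccc(O[Si](C)(C)C(C)(C)C)c(OC)c1)O3)O2 | intermediate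
28 | BCD–CH2OH | OCc1cc(OC)c2c(c1)[C@@H](CO[Si](C)(C)C(C)(C)C)[C@H](c1cc(OC)c3c(c1)[C@H](CO[Si](C)(C)C(C)(C)C)[C@@H](c1ccc(O[Si](C)(C)C(C)(C)C)c(OC)c1)O3)O2 | intermediate
29 | BCD–CH2 2,2,2-trichloroacetimidate | N=C(OCc1cc(OC)c2c(c1)[C@@H](CO[Si](C)(C)C(C)(C)C)[C@H](c1cc(OC)c3c(c1)[C@H](CO[Si](C)(C)C(C)(C)C)[C@@H](c1ccc(O[Si](C)(C)C(C)(C)C)c(OC)c1)O3)O2)C(Cl)(Cl)Cl | intermediate
30 | 4-methoxy-4-oxobutanoic acid | COC(=O)CCC(=O)O | starting material
31 | mixed anhydride of acid 30 and pivalic acid (formed in situ) | COC(=O)CCC(=O)OC(=O)C(C)(C)C | intermediate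
32 | methyl 4-[(4S)-4-benzyl-2-oxo-1,3-oxazolidin-3-yl]-4-oxobutanoate | COC(=O)CCC(=O)N1[C@@H](Cc2ccccc2)COC1=O | intermediate
33 | (Z)-dibutylboron enolate of 32 (formed in situ) | COC(=O)C/C=C(\OB(CCCC)CCCC)N1[C@@H](Cc2ccccc2)COC1=O | intermediate
34 | methyl (3S,4S)-3-{[(4S)-4-benzyl-2-oxo-1,3-oxazolidin-3-yl]carbonyl}-4-hydroxy-4-(ArA)butanoate (formed in situ) | COC(=O)C[C@H](C(=O)N1[C@@H](Cc2ccccc2)COC1=O)[C@H](O)c1ccc(O[Si](C(C)C)(C(C)C)C(C)C)c(OC)c1 | intermediate
35 | (4S)-4-benzyl-3-{[(2S,3S)-2-(ArA)-5-oxooxolan-3-yl]carbonyl}-1,3-oxazolidin-2-one | COc1cc(ccc1O[Si](C(C)C)(C(C)C)C(C)C)[C@@H]1[C@@H](C(=O)N2[C@@H](Cc3ccccc3)COC2=O)CC(=O)O1 | intermediate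
36 | (2S,3S)-2-(ArA)-5-oxooxolane-3-carboperoxoic acid (formed in situ) | COc1cc(ccc1O[Si](C(C)C)(C(C)C)C(C)C)[C@@H]1[C@@H](C(=O)OO)CC(=O)O1 | intermediate
37 | (2S,3S)-2-(ArA)-5-oxooxolane-3-carboxylic acid | COc1cc(ccc1O[Si](C(C)C)(C(C)C)C(C)C)[C@@H]1[C@@H](C(=O)O)CC(=O)O1 | intermediate
38 | (4R,5S)-4-(hydroxymethyl)-5-(ArA)oxolan-2-one | COc1cc(ccc1O[Si](C(C)C)(C(C)C)C(C)C)[C@@H]1[C@@H](CO)CC(=O)O1 | intermediate
39 | (4R,5S)-4-{[(BCD)methoxy]methyl}-5-(ArA)oxolan-2-one | COc1cc(ccc1O[Si](C(C)C)(C(C)C)C(C)C)[C@@H]1[C@@H](COCc2cc(OC)c3c(c2)[C@@H](CO[Si](C)(C)C(C)(C)C)[C@H](c2cc(OC)c4c(c2)[C@H](CO[Si](C)(C)C(C)(C)C)[C@@H](c2ccc(O[Si](C)(C)C(C)(C)C)c(OC)c2)O4)O3)CC(=O)O1 | intermediate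
40 | lithium enolate of 39 (formed in situ) | COc1cc(ccc1O[Si](C(C)C)(C(C)C)C(C)C)[C@@H]1[C@@H](COCc2cc(OC)c3c(c2)[C@@H](CO[Si](C)(C)C(C)(C)C)[C@H](c2cc(OC)c4c(c2)[C@H](CO[Si](C)(C)C(C)(C)C)[C@@H](c2ccc(O[Si](C)(C)C(C)(C)C)c(OC)c2)O4)O3)C=C(O[Li])O1 | intermediate
41 | 3-(trifluoroacetyl) derivative of 39, C3 unassigned (formed in situ) | COc1cc(ccc1O[Si](C(C)C)(C(C)C)C(C)C)[C@@H]1[C@@H](COCc2cc(OC)c3c(c2)[C@@H](CO[Si](C)(C)C(C)(C)C)[C@H](c2cc(OC)c4c(c2)[C@H](CO[Si](C)(C)C(C)(C)C)[C@@H](c2ccc(O[Si](C)(C)C(C)(C)C)c(OC)c2)O4)O3)C(C(=O)C(F)(F)F)C(=O)O1 | intermediate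
42 | (4R,5S)-3-diazo-4-{[(BCD)methoxy]methyl}-5-(ArA)oxolan-2-one | COc1cc(ccc1O[Si](C(C)C)(C(C)C)C(C)C)[C@@H]1[C@@H](COCc2cc(OC)c3c(c2)[C@@H](CO[Si](C)(C)C(C)(C)C)[C@H](c2cc(OC)c4c(c2)[C@H](CO[Si](C)(C)C(C)(C)C)[C@@H](c2ccc(O[Si](C)(C)C(C)(C)C)c(OC)c2)O4)O3)C(=[N+]=[N-])C(=O)O1 | intermediate
43 | (1S,2R,5R,6S)-2-(BCD)-6-(ArA)-3,7-dioxabicyclo[3.3.0]octan-8-one (C2 aryl endo, C6 aryl exo) | COc1cc(ccc1O[Si](C(C)C)(C(C)C)C(C)C)[C@@H]1[C@H]2CO[C@@H](c3cc(OC)c4c(c3)[C@@H](CO[Si](C)(C)C(C)(C)C)[C@H](c3cc(OC)c5c(c3)[C@H](CO[Si](C)(C)C(C)(C)C)[C@@H](c3ccc(O[Si](C)(C)C(C)(C)C)c(OC)c3)O5)O4)[C@H]2C(=O)O1 | intermediate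
44 | (1S,2R,5R,6S)-2-(desilylated BCD)-6-(4-hydroxy-3-methoxyphenyl)-3,7-dioxabicyclo[3.3.0]octan-8-one | COc1cc(ccc1O)[C@@H]1[C@H]2CO[C@@H](c3cc(OC)c4c(c3)[C@@H](CO)[C@H](c3cc(OC)c5c(c3)[C@H](CO)[C@@H](c3ccc(O)c(OC)c3)O5)O4)[C@H]2C(=O)O1 | intermediate
45 | ring A p-quinone methide carboxylate from 44 (formed in situ) | COC1=CC(=C[C@H]2CO[C@@H](c3cc(OC)c4c(c3)[C@@H](CO)[C@H](c3cc(OC)c5c(c3)[C@H](CO)[C@@H](c3ccc(O)c(OC)c3)O5)O4)[C@H]2C(=O)[O-])C=CC1=O | intermediate
46 | (2R,3S,4R)-2-(desilylated BCD)-4-(4-hydroxy-3-methoxybenzyl)oxolane-3-carboxylic acid | COc1cc(C[C@H]2CO[C@@H](c3cc(OC)c4c(c3)[C@@H](CO)[C@H](c3cc(OC)c5c(c3)[C@H](CO)[C@@H](c3ccc(O)c(OC)c3)O5)O4)[C@H]2C(=O)O)ccc1O | intermediate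
47 | CNP0395728.1: (2R,3R,4R)-2-(desilylated BCD)-4-(4-hydroxy-3-methoxybenzyl)-3-(hydroxymethyl)oxolane | COc1cc(C[C@H]2CO[C@@H](c3cc(OC)c4c(c3)[C@@H](CO)[C@H](c3cc(OC)c5c(c3)[C@H](CO)[C@@H](c3ccc(O)c(OC)c3)O5)O4)[C@H]2CO)ccc1O | target

Total step count: 30. Longest linear sequence: 24 steps (methyl vanillate 3 to 47 through steps 2–13, 15–20 and 25–30).

Steps most likely to fail

Step 27. The carbene may be lost to 1,2-hydride migration from C4–H (butenolide formation) before it inserts, or the endo preference at C2 may erode. The fallback sets out from 38 and 27 and comes back at 43. The hydroxyl of 38 would be silylated (Et3SiCl, imidazole) to the O-triethylsilyl lactone F1. Its lithium enolate (LiN(SiMe3)2, 2.2 equiv, THF, −78 → 0 °C) would be acylated by methyl ester 27 in a crossed Claisen condensation to the α-aroyl lactone F2. PPTS in MeOH, then catalytic TsOH in toluene, would remove the triethylsilyl group and dehydrate the resulting hemiketal to the bicyclic enol ether lactone F3, with its C=C between the ring B carbon and the lactone α-carbon. Hydrogenation (H2, Rh on Al2O3, EtOAc) from the convex face would add both hydrogens cis to the ring-fusion hydrogen and so should give 43 with the ring B aryl endo.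

Step 29. The 1,6-elimination may lose out to solvolytic opening of the lactone, or the quinone methide may tautomerise to the styrene before hydride capture. The fallback sets out from 43 and comes back at 47. LiBH4 (THF, 0 °C → rt) would reduce the lactone to the 1,4-diol F4. TBSCl and imidazole would silylate only the primary hydroxyl to give the primary TBS ether F5. 1,1'-Thiocarbonyldiimidazole (DMAP, CH2Cl2) would convert the ring A benzylic alcohol into the imidazolylthiocarbonyl derivative F6. Barton–McCombie deoxygenation (Bu3SnH, Et3B, air, toluene, rt) would give the fully silylated target F7, and TBAF would then give 47.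

Step 25. Acid may rearrange the imidate to the N-benzyl trichloroacetamide, ionise the dihydrobenzofuran benzylic ethers, or promote acyl migration in the hydroxymethyl lactone. The fallback sets out from 28 and 38 and comes back at 39. MnO2 would oxidise 28 to the aldehyde F8, and Me3SiCl with Et3N would convert 38 into its trimethylsilyl ether F9. Reductive etherification of F8 with F9 (Et3SiH, BiBr3 cat., MeCN, 0 °C) would give 39 without a benzylic leaving group ever being present.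

Further compounds

F1 | step 27 | (4R,5S)-5-(ArA)-4-[(triethylsilyloxy)methyl]oxolan-2-one | COc1cc(ccc1O[Si](C(C)C)(C(C)C)C(C)C)[C@@H]1[C@@H](CO[Si](CC)(CC)CC)CC(=O)O1
F2 | step 27 | 3-(BCD-carbonyl) derivative of F1 (α-aroyl lactone, C3 unassigned) | COc1cc(ccc1O[Si](C(C)C)(C(C)C)C(C)C)[C@@H]1[C@@H](CO[Si](CC)(CC)CC)C(C(=O)c2cc(OC)c3c(c2)[C@@H](CO[Si](C)(C)C(C)(C)C)[C@H](c2cc(OC)c4c(c2)[C@H](CO[Si](C)(C)C(C)(C)C)[C@@H](c2ccc(O[Si](C)(C)C(C)(C)C)c(OC)c2)O4)O3)C(=O)O1
F3 | step 27 | (5R,6S)-2-(BCD)-6-(ArA)-3,7-dioxabicyclo[3.3.0]oct-1-en-8-one | COc1cc(ccc1O[Si](C(C)C)(C(C)C)C(C)C)[C@@H]1[C@H]2COC(c3cc(OC)c4c(c3)[C@@H](CO[Si](C)(C)C(C)(C)C)[C@H](c3cc(OC)c5c(c3)[C@H](CO[Si](C)(C)C(C)(C)C)[C@@H](c3ccc(O[Si](C)(C)C(C)(C)C)c(OC)c3)O5)O4)=C2C(=O)O1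
F4 | step 29 | 1,4-diol from lactone reduction of 43: (S)-benzylic alcohol at ring A and C3 hydroxymethyl on the all-cis tetrahydrofuran | COc1cc(ccc1O[Si](C(C)C)(C(C)C)C(C)C)[C@@H](O)[C@H]1CO[C@@H](c2cc(OC)c3c(c2)[C@@H](CO[Si](C)(C)C(C)(C)C)[C@H](c2cc(OC)c4c(c2)[C@H](CO[Si](C)(C)C(C)(C)C)[C@@H](c2ccc(O[Si](C)(C)C(C)(C)C)c(OC)c2)O4)O3)[C@H]1CO
F5 | step 29 | primary TBS ether of F4 | COc1cc(ccc1O[Si](C(C)C)(C(C)C)C(C)C)[C@@H](O)[C@H]1CO[C@@H](c2cc(OC)c3c(c2)[C@@H](CO[Si](C)(C)C(C)(C)C)[C@H](c2cc(OC)c4c(c2)[C@H](CO[Si](C)(C)C(C)(C)C)[C@@H](c2ccc(O[Si](C)(C)C(C)(C)C)c(OC)c2)O4)O3)[C@H]1CO[Si](C)(C)C(C)(C)C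
F6 | step 29 | O-(imidazol-1-ylthiocarbonyl) derivative of F5 at the ring A benzylic oxygen | COc1cc(ccc1O[Si](C(C)C)(C(C)C)C(C)C)[C@@H](OC(=S)n1ccnc1)[C@H]1CO[C@@H](c2cc(OC)c3c(c2)[C@@H](CO[Si](C)(C)C(C)(C)C)[C@H](c2cc(OC)c4c(c2)[C@H](CO[Si](C)(C)C(C)(C)C)[C@@H](c2ccc(O[Si](C)(C)C(C)(C)C)c(OC)c2)O4)O3)[C@H]1CO[Si](C)(C)C(C)(C)C
F7 | step 29 | fully silylated 47 (ring A O-TIPS, ring D O-TBS, three CH2O-TBS) | COc1cc(C[C@H]2CO[C@@H](c3cc(OC)c4c(c3)[C@@H](CO[Si](C)(C)C(C)(C)C)[C@H](c3cc(OC)c5c(c3)[C@H](CO[Si](C)(C)C(C)(C)C)[C@@H](c3ccc(O[Si](C)(C)C(C)(C)C)c(OC)c3)O5)O4)[C@H]2CO[Si](C)(C)C(C)(C)C)ccc1O[Si](C(C)C)(C(C)C)C(C)C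
F8 | step 25 | BCD–CHO | O=Cc1cc(OC)c2c(c1)[C@@H](CO[Si](C)(C)C(C)(C)C)[C@H](c1cc(OC)c3c(c1)[C@H](CO[Si](C)(C)C(C)(C)C)[C@@H](c1ccc(O[Si](C)(C)C(C)(C)C)c(OC)c1)O3)O2
F9 | step 25 | (4R,5S)-5-(ArA)-4-[(trimethylsilyloxy)methyl]oxolan-2-one | COc1cc(ccc1O[Si](C(C)C)(C(C)C)C(C)C)[C@@H]1[C@@H](CO[Si](C)(C)C)CC(=O)O1
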